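Compare two half-lives in these flasks, the one with which substrate goes and the one with which open intermediate goes, because the order of those two clocks tells you what is in the flask when you stop.

| setting | theta | eta | delta | south-east | east | south-west |
|---|---|---|---|---|---|---|
| substrate | 0.010 M | 0.010 M | 0.010 M | 0.010 M | 0.010 M | 0.010 M |
| partner | 1 equiv | 1 equiv | 1 equiv | 1.00 equiv | 1.00 equiv | 1.00 equiv |
| reagent | 0.96 equiv | 1.6 equiv | 1.9 equiv | 1.70 equiv | 1.10 equiv | 2.50 equiv |
| remark | run made earlier | run made earlier | run made earlier |  |  |  |
| time |  |  |  | 20 h | 20 h | 20 h |

| run | time / h | side product / % | open intermediate / % | substrate / % | target / % |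
|---|---|---|---|---|---|
| theta | 1.00 | 3 | 14 | 87 | 1 |
| theta | 2.00 | 0 | 28 | 72 | 4 |
| theta | 4.00 | 0 | 38 | 60 | 5 |
| theta | 8.00 | 2 | 42 | 47 | 8 |
| theta | 15.0 | 1 | 43 | 42 | 16 |
| eta | 1.33 | 0 | 31 | 71 | 2 |
| eta | 4.00 | 2 | 52 | 42 | 3 |
| eta | 6.00 | 3 | 60 | 30 | 8 |
| eta | 10.0 | 1 | 63 | 20 | 15 |
| eta | 15.0 | 0 | 60 | 17 | 25 |
| delta | 1.33 | 0 | 34 | 61 | 1 |
| delta | 4.00 | 1 | 61 | 33 | 2 |
| delta | 6.00 | 0 | 63 | 26 | 12 |
| delta | 10.0 | 0 | 63 | 15 | 20 |
| delta | 15.0 | 3 | 62 | 10 | 30 |

(standard deviation of a reading: 2 percentage points)

- what was read earlier has a scatter of 2 percentage points, one standard deviation
- a reading or a percentage of target counts all its forms, free or not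

- which of these there is most of at the end, counted by the substrate in it, south-east (target / side product / open intermediate / substrate)
- which of these there is most of at the end, counted by the substrate in it, east (target / side product / open intermediate / substrate)
- which of these there is most of at the end, counted by the substrate in it, south-west (target / side product / open intermediate / substrate)
- amount of the one of these that there is most of at the end, in percent of the substrate charged, south-east
- amount of the one of these that there is most of at the end, in percent of the substrate charged, east
- amount of the one of these that there is most of at the end, in percent of the substrate charged, south-west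

1. A half-life belongs to a first-order loss, where a fixed fraction goes in each equal stretch of time. Call the substrate's half-life at its first rate t_A. The first delta reading gives t_A = 1.87 h, while the first theta reading, with less reagent, gives a longer 4.98 h. So t_A shortens as reagent rises, roughly as a pseudo-first-order constant would.

2. Suppose that target grows in proportion to the open intermediate standing in the flask. Between the last two eta readings, that gain gives a constant k_I = 0.0325 h⁻¹, and the same reckoning on delta gives 0.0320 h⁻¹. Your carried quantity is t_I = ln(2)/k_I, the half-life of open intermediate on its way to target, which is 21.3 h as a reading. As read, t_I is longer than t_A, so on these readings target forms more slowly than substrate opens.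

3. Target passes open intermediate about one t_I after the substrate has opened, so my rule puts the crossing near t_A + t_I. South-west has the most reagent, so scale delta's t_A down to 1.42 h. The crossing then falls near 22.7 h, later than 20 h, though narrowly given the scatter. East and south-east open more slowly, so I expect open intermediate to lead in each flask.

4. The forecast agrees on the leader, with 54% for south-east, 45% for east and 52% for south-west. Of south-west it says: “This is the closest call, but intermediate probably still leads.”

5. The equations behind the flasks are these.

    open intermediate + second intermediate → target (k = 0.670 M⁻¹ min⁻¹)
    reagent ⇌ dormant form (K = 2.50, k = 4.50 × 10⁻⁴ min⁻¹)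
    substrate + reagent → open intermediate (k = 0.340 M⁻¹ min⁻¹)
    2 second intermediate → homo product (k = 0.240 M⁻¹ min⁻¹)
    crystals ⇌ target, rate k5*(cs5 - [target]) while solid is left; crystals form when [target] > cs5 (solubility = 8.40 mM, k = 0.0250 min⁻¹)
    substrate + second intermediate → side product (k = 0.00870 M⁻¹ min⁻¹)
    reagent + partner → second intermediate (k = 0.0750 M⁻¹ min⁻¹)

6. South-east, east and south-west end with open intermediate in the lead, at 57.1%, 50.0% and 51.5%. East stands 5 percentage points above the forecast, with its reagent at 5.18% of its charge. East's own target gain between 10.0 h and 20.0 h gives t_I = 48.5 h, longer than the 21.3 h read from eta. Now take a neighbour of south-east with 0.040 M of substrate. Scaling t_I by concentration, as for a second-order step, gives 5.33 h, shorter than 20 h, and that flask ends with target, crystals counted, at 52.3% against 45.3% of open intermediate.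

(The earlier runs and the new flask stem from a simulated flask on assumed constants; the scatter is artificial.)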